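The data come from a simulation with made-up constants; the scatter is artificial.

Take the easy step first: mix the charge of the red flask and follow one molecule of starting material.

| flask | starting material | partner | protic impurity | remark | time |
|---|---|---|---|---|---|
| birch | 0.16 M | 0.24 M | 0.032 M | run made earlier |  |
| larch | 0.22 M | 0.24 M | 0.032 M | run made earlier |  |
| cedar | 0.35 M | 0.24 M | 0.032 M | run made earlier |  |
| blue | 0.16 M (fed, over 64.0 min) | 0.240 M | 0.0320 M | a stirred flask in which starting material is dosed at a steady rate over 64.0 min without added volume, worked up at 80 min | 80 min |
| grey | 0.16 M | 0.240 M | 0.0320 M | one stirred flow tank at steady state, fed with the mixture as stated, mean residence time 240 min |  |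
| teal | 0.16 M | 0.240 M | 0.0320 M | one stirred flow tank at steady state, fed with the mixture as stated, mean residence time 80 min |  |
| red | 0.16 M | 0.240 M | 0.0320 M | everything together in a closed stirred flask, run for 80 min | 80 min |

| run | time / min | target / % | isomer of the product / % |
|---|---|---|---|
| birch | 4.00 | 0.4 | 0 |
| birch | 8.00 | 0 | 0 |
| birch | 20.0 | 0.6 | 0 |
| birch | 50.0 | 2.4 | 0.4 |
| larch | 20.0 | 0.5 | 0.4 |
| larch | 40.0 | 3.0 | 0.2 |
| larch | 60.0 | 1.9 | 0 |
| larch | 80.0 | 5.6 | 0.8 |
| cedar | 10.0 | 0 | 0 |
| cedar | 30.0 | 0.4 | 0.3 |
| cedar | 50.0 | 2.6 | 0.5 |
| cedar | 80.0 | 4.5 | 0.3 |

(scatter of a reading: 0.5 percentage points)

- the stated concentrations are those of everything mixed, before any reaction; amounts are the same in each set-up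
- the analysis behind the earlier runs scatters by 0.5 percentage points, standard deviation
- the feed brings no volume worth counting
- the earlier runs were made in a closed, stirred flask

* order of the set-ups by the share of target in all that became target or isomer of the product or over-reaction product, at the outlet or at the end, highest first (blue / grey / teal / red)
* share of target in all that became target or isomer of the product or over-reaction product, at the outlet or at the end, blue
* share of target in all that became target or isomer of the product or over-reaction product, at the outlet or at the end, grey
* share of target in all that became target or isomer of the product or over-reaction product, at the outlet or at the end, teal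
* share of target in all that became target or isomer of the product or over-reaction product, at the outlet or at the end, red

Begin with the first minutes. At 20.0 min the birch run shows 0.6% target and the larch run shows 0.5%, close to the scatter of 0.5 percentage points. So read a lag at the start.

Move to the middle. Target climbs, and at 80.0 min the larch run reads 5.6% and the cedar run 4.5%. Pool those two last readings with their isomer: target takes 90.2% of the two. Call this reading f, the first fork of the selectivity. Its isomer readings, 0.8% and 0.3%, are of the size of the scatter, so hold it loosely.

Now go to the end. The runs did not read over-reaction product. Take it to form from target already in the vessel, and ask how long target has sat. In the red flask, take making as steady: a target molecule is on average 40.0 min old at work-up. Call this mean time in the vessel the target's age θ.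

Dosing shifts making later. Take it as proportional to the dosed amount, and blue gets 27.6 min. In a tank, a fresh molecule leaves at the same rate as an old one, so θ is the residence time: 80.0 min in teal and 240 min in grey.

Put the second fork in the tank. Suppose target is lost at first-order rate k. It then leaves intact with chance 1/(1+kθ). My reckoning is f times that chance. With k unread, I commit to the order of age, blue, red, teal, grey, and to no number for the tanks.

The forecast gave the order blue > red > teal > grey, with 88% for blue, 87.5% for red, 87% for teal and 84% for grey, and said “Differences between blue, red and teal are within noise”.

The flask gives 84.3% for blue, 80.3% for red, 65.8% for teal and 40.9% for grey, in the order blue > red > teal > grey.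

    starting material + partner → intermediate + released group (k = 1.83 × 10⁻⁴ /M/s)
    intermediate ⇌ target (K = 1.30, k = 2.50 × 10⁻⁴ /s)
    intermediate ⇌ isomer of the product (K = 2.20, k = 1.29 × 10⁻⁵ /s)
    partner + protic impurity → quenched reagent (k = 0.0224 /M/s)
    target → over-reaction product (k = 8.38 × 10⁻⁵ /s)

Compare grey with blue. Take away the loss of target to over-reaction product, and the gap between them shrinks from 43 points to 9.1 points. With target lost at k = 8.38 × 10⁻⁵ /s, grey's age gives f/(1+kθ) = 40.9%, against 40.9% in the flask. Blue left until 800 min has, with making taken as steady, an age of 400 min; f times the surviving part of steadily made target gives 22.0%, against a simulated 17.7%.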